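3 questions stand on this flask, two orders at the outset and one share left at 23 h, and two chemists split over them.

| flask | starting material | free catalyst | product | time |
|---|---|---|---|---|
| ochre | 200 mM | 0.400 mM |  |  |
| grey | 200 mM | 0.200 mM |  |  |
| blue | 100 mM | 0.400 mM |  |  |
| teal | 200 mM | 0.400 mM | 60.0 mM | 23 h |

- ochre run (time / h: [starting material] / mM): 0.92: 180.4; 1.8: 177.2; 3.3: 165.3; 6.3: 152.7; 12: 128.2; 23: 85.5
- grey run (time / h: [starting material] / mM): 0.92: 192.0; 1.8: 185.1; 3.3: 177.3; 6.3: 163.0; 12: 132.0; 23: 89.1
- blue run (time / h: [starting material] / mM): 0.92: 74.8; 1.8: 73.6; 3.3: 69.6; 6.3: 65.0; 12: 49.4; 23: 32.0

(readings scatter by 2 mM)

* reaction order in [free catalyst] at the outset, round the charge of the ochre run, defined at two percent of the starting material turned into product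
* reaction order in [starting material] at the outset, round the charge of the ochre run, defined at two percent of the starting material turned into product (one fixed amount of product, the same in the runs compared)
* starting material in the teal run at 23 h, as a share of the starting material charged

- Overall: starting material -> product, with free catalyst as catalyst.
- Constant volume, constant temperature.
- What is held in complexes is read along with the free species.
- An order is taken over about fifteen percent of the charge, up and down.

From 3.3 h to 23 h the ochre run falls at 0.0335 h⁻¹ and the grey run, with half the catalyst, at 0.0349 h⁻¹. Their mean, 0.0342 h⁻¹, is worth freezing as the background constant: the fraction of the remaining starting material lost per hour once the early drop is over, a first-order rate constant. The blue run reads 0.0394 h⁻¹, a rougher figure, with a scatter of 2 mM on 32.0 mM.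

Over 23 h that constant leaves a survival of 45.5%. Dividing each last reading by it carries the line back to the start and shows the early drop: 12.3 mM in ochre, 4.36 mM in grey, 29.7 mM in blue.

The first chemist argues from these drops. Ochre's is larger than grey's, and blue's, on the smaller charge, is larger than ochre's, so the catalyst looks like the heart of the flask, with a positive order in catalyst and a negative one in starting material. He expects the 60.0 mM of product in the teal run to silence the catalyst and leave the bare line's 45.5%.

The second chemist answers that ochre loses less in its drop than along its line, where 102 mM goes. Whether the teal run keeps the drop or not moves its share by 2.8 percentage points.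

I side with the second. The drops are totals, not rates, so I take the signs of the orders from them and no values. No earlier run holds added product, so I give the teal run ochre's drop, which leaves 42.8%.

The forecast says “This looks like an uncatalysed background reaction.” and gives 2.8, −1.2 and 44%, a share above mine.

The flask gives an order of 2.1 in free catalyst, −0.68 in starting material, and 42.8% left in the teal run.

    free catalyst + starting material ⇌ catalyst-substrate complex, settled at all times (97.60 M⁻¹)
    catalyst-substrate complex + free catalyst → product + 2 free catalyst (4.572 × 10⁶ M⁻¹ h⁻¹)
    starting material → product (0.03420 h⁻¹)
    catalyst-substrate complex → spent catalyst + starting material (1.573 h⁻¹)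

Without the uncatalysed conversion of starting material into product, the teal run keeps 94.2% at 23 h instead of 42.8%, which makes that conversion the main reason, and the survival applied to the share without it gives 42.9%. The first chemist keeps the outset: at two percent turned, the ochre run makes product at 31 mM h⁻¹, faster than the 6.84 mM h⁻¹ of the background constant times the charge. In the grey run, the constant by itself puts half turned at 20.3 h, and the flask reaches it at 19.8 h.

The data come from a simulation for substances that don't exist.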